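**Retrosynthetic overview**

- The target is numbered from the carboxyl carbon C1. Its only ring is the 1,2-dioxolane C3–C4–C5–O1–O2 (O2 on C3, O1 on C5), and the chain starts at C6. The C2–C3 bond is cut first: ester hydrolysis, then capture of a dioxolan-3-ylium ion, generated from the 3-methoxy-1,2-dioxolane, by an acetate silyl ketene acetal.
- The strategy rests on the unit C5–O1–O2–C3 bridged by C4. It is H2O2 added across a 4-methylalk-3-en-2-one, with O1 on the β-carbon and O2 on the carbonyl carbon. The ring is therefore closed once, as the 3-hydroxy peroxyhemiketal, from the (E)-enone and aqueous H2O2 under a cinchona primary amine salt.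
- The (E)-C(CH3)=CH unit of the enone comes from syn-methylalumination of a terminal alkyne, followed by iodinolysis and acylation. This fixes the alkene geometry that the asymmetric step needs.
- The alkyne comes from a methyl ketone. The methyl at target C7 is set by copper-catalysed asymmetric addition of MeMgBr to an enone. Target C9 and the phenyloctyl chain come from (R)-citronellal by cross-metathesis with 6-phenylhex-1-ene, hydrogenation and Wittig olefination.

Key step: step 8

Assumption: the hand of each chiral catalyst (the Josiphos enantiomer in step 4, the quinidine-derived epi-amine in step 8) is written for the sense of induction expected by analogy with simpler enones; each is checked on a model enone first, and its enantiomer or pseudoenantiomer is used instead if the sense proves reversed.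

**Route**

Step 1
Reactants: 1 (R)-citronellal; 2 6-phenylhex-1-ene
Product: 3 (3R)-3-methyl-11-phenylundec-6-enal (E/Z mixture)
Conditions: 2 (3 equiv), second-generation Grubbs catalyst RuCl2(=CHPh)(H2IMes)(PCy3) (3 mol%), CH2Cl2, 40 °C
Reagents that add atoms: none
Why: Olefin cross-metathesis between the terminal alkene of 2 and the trisubstituted alkene of 1 should be driven by loss of volatile 2-methylpropene; the alkene geometry is irrelevant because it is hydrogenated next, and the C3 centre is not touched.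

Step 2
Reactants: 3 (3R)-3-methyl-11-phenylundec-6-enal
Product: 4 (3R)-3-methyl-11-phenylundecanal
Conditions: H2 (1 atm), 10% Pd/C, EtOAc, rt
Reagents that add atoms: none
Why: Heterogeneous catalytic hydrogenation should saturate the disubstituted alkene while the aliphatic aldehyde and the arene survive at ambient pressure in a non-alcoholic solvent.

Step 3
Reactants: 4 (3R)-3-methyl-11-phenylundecanal; 5 1-(triphenylphosphoranylidene)propan-2-one
Product: 6 (3E,6R)-6-methyl-14-phenyltetradec-3-en-2-one
Conditions: 5 (1.3 equiv), toluene, 90 °C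
Reagents that add atoms: none
Why: Wittig olefination with a stabilised acyl ylide should give the (E)-enone under thermodynamic control of the oxaphosphetane pathway.

Step 4
Reactants: 6 (3E,6R)-6-methyl-14-phenyltetradec-3-en-2-one
Product: 7 (4S,6R)-4,6-dimethyl-14-phenyltetradecan-2-one
Conditions: MeMgBr (1.3 equiv, slow addition), CuBr·SMe2 (5 mol%), (S)-1-[(Rp)-2-(diphenylphosphino)ferrocenyl]ethyldicyclohexylphosphine [(S,R)-Josiphos, 6 mol%], t-BuOMe, −75 °C; aq. NH4Cl
Reagents that add atoms: methylmagnesium bromide, SMILES C[Mg]Br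
Why: Copper-catalysed asymmetric conjugate addition of a Grignard reagent to an acyclic enone; the ferrocenyl diphosphine–copper complex selects the enone face, so the new C4 centre (S, anti to the C6 methyl) is set by the catalyst, the existing centre being one methylene away and too remote to override it.

Step 5
Reactants: 7 (4S,6R)-4,6-dimethyl-14-phenyltetradecan-2-one
Product: 9 (4S,6R)-4,6-dimethyl-14-phenyltetradec-1-yne, via enol phosphate 8 (not isolated)
Conditions: LiN(i-Pr)2 (1.1 equiv), THF, −78 °C; ClP(O)(OEt)2, −78 °C to rt; LiN(i-Pr)2 (2.3 equiv), −78 °C to rt; aq. NH4Cl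
Reagents that add atoms: none
Why: Kinetic deprotonation on the methyl side, O-phosphorylation and base-induced β-elimination of the terminal enol phosphate is the standard conversion of a methyl ketone into a 1-alkyne; neither stereocentre is α to the carbonyl, so both are retained.

Step 6
Reactants: 9 (4S,6R)-4,6-dimethyl-14-phenyltetradec-1-yne
Product: 11 (1E,4S,6R)-1-iodo-2,4,6-trimethyl-14-phenyltetradec-1-ene, via alkenylalane 10 (not isolated)
Conditions: AlMe3 (2 equiv), Cp2ZrCl2 (20 mol%), CH2Cl2, 0 °C to rt; then I2 (1.2 equiv), THF, −30 °C to 0 °C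
Reagents that add atoms: trimethylaluminium, SMILES C[Al](C)C; iodine, SMILES II
Why: Negishi zirconium-catalysed carboalumination adds CH3 and Al syn across the alkyne with methyl on the internal carbon, and iodinolysis of the alkenyl–aluminium bond proceeds with retention, which defines the E geometry.

Step 7
Reactants: 11 (1E,4S,6R)-1-iodo-2,4,6-trimethyl-14-phenyltetradec-1-ene
Product: 13 (3E,6S,8R)-4,6,8-trimethyl-16-phenylhexadec-3-en-2-one, via alkenyllithium 12 (not isolated)
Conditions: t-BuLi (2.1 equiv), Et2O, −78 °C; then CH3C(O)N(OMe)Me (1.5 equiv), −78 °C to 0 °C; aq. NH4Cl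
Reagents that add atoms: N-methoxy-N-methylacetamide, SMILES CC(=O)N(C)OC
Why: Lithium–iodine exchange with retention of alkene geometry followed by acyl substitution on a Weinreb amide, which stops at the ketone stage, should give the (E)-enone without over-addition.

Step 8
Reactants: 13 (3E,6S,8R)-4,6,8-trimethyl-16-phenylhexadec-3-en-2-one; 14 hydrogen peroxide
Product: 16 (5S)-5-[(2S,4R)-2,4-dimethyl-12-phenyldodecyl]-3,5-dimethyl-1,2-dioxolan-3-ol (both C3 epimers), via hydroperoxy ketone 15 (not isolated)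
Conditions: 9-amino-9-deoxy-epi-quinidine (10 mol%), Cl3CCO2H (10 mol%), 50% aq. H2O2 (3 equiv), 1,4-dioxane, 30 °C
Reagents that add atoms: none
Why: Proposed new method: the primary ammonium trichloroacetate should activate the methyl ketone of 13 as its ketiminium, H2O2 held by hydrogen bonding to the protonated quinuclidine adds to the Si face of C4 (the future ring C5), and hydrolysis releases hydroperoxy ketone 15, whose OOH adds to the C2 carbonyl in a 5-exo-trig closure to give the 1,2-dioxolane as hemiketal 16. The closest known reaction is the same amine-salt-catalysed hydroperoxidation of β-monosubstituted acyclic enones to 3-hydroxy-1,2-dioxolanes, together with the related epoxidation of 3-substituted cyclic enones; an acyclic β,β-disubstituted enone, which gives a fully substituted C–O centre, has not been shown. The new centre at ring C5 (S) is set by the catalyst alone, because the nearest existing centre (C6 of 13) is one methylene away and cannot direct; the hemiketal carbon forms as both epimers, which does not matter because it is ionised in step 10. The step needs enantioface selectivity at a β-carbon whose two substituents (CH3 and CH2R) differ little in size, and this is secured by the defined E geometry of 13 and by the methyl ketone, which condenses readily and keeps the chain away from the catalyst; the moderate temperature limits E/Z scrambling through the dienamine. Closure to the hemiketal should remove 15 from retro-addition and from Weitz–Scheffer epoxide formation.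

Step 9
Reactants: 16 (5S)-5-[(2S,4R)-2,4-dimethyl-12-phenyldodecyl]-3,5-dimethyl-1,2-dioxolan-3-ol
Product: 17 (5S)-5-[(2S,4R)-2,4-dimethyl-12-phenyldodecyl]-3-methoxy-3,5-dimethyl-1,2-dioxolane (both C3 epimers)
Conditions: MeOH, p-TsOH·H2O (5 mol%), rt
Reagents that add atoms: methanol, SMILES CO
Why: Acid-catalysed ketal exchange converts the cyclic peroxyhemiketal into its mixed methyl peroxyketal, a known transformation of 3-hydroxy-1,2-dioxolanes; C5 is not involved and both C3 epimers serve in the next step.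

Step 10
Reactants: 17 (5S)-5-[(2S,4R)-2,4-dimethyl-12-phenyldodecyl]-3-methoxy-3,5-dimethyl-1,2-dioxolane
Product: 19 methyl 2-[(3R,5S)-5-[(2S,4R)-2,4-dimethyl-12-phenyldodecyl]-3,5-dimethyl-1,2-dioxolan-3-yl]acetate, via peroxycarbenium ion 18 (not isolated)
Conditions: TiCl4 (1.1 equiv), tert-butyl[(1-methoxyethenyl)oxy]dimethylsilane (3 equiv), CH2Cl2, −78 °C; aq. NaHCO3
Reagents that add atoms: tert-butyl[(1-methoxyethenyl)oxy]dimethylsilane, SMILES C=C(OC)O[Si](C)(C)C(C)(C)C
Why: Lewis acid ionisation of the peroxyketal and Mukaiyama-type capture of the planar dioxolan-3-ylium ion by the silyl ketene acetal is a known displacement of 3-alkoxy-1,2-dioxolanes; attack anti to the larger C5 substituent (the β-branched chain, not the methyl) should set C3 as R, with CH2CO2Me trans to the chain.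

Step 11
Reactants: 19 methyl 2-[(3R,5S)-5-[(2S,4R)-2,4-dimethyl-12-phenyldodecyl]-3,5-dimethyl-1,2-dioxolan-3-yl]acetate
Product: 20 2-[(3R,5S)-5-[(2S,4R)-2,4-dimethyl-12-phenyldodecyl]-3,5-dimethyl-1,2-dioxolan-3-yl]acetic acid
Conditions: LiOH·H2O (3 equiv), THF/H2O (3:1), 0 °C to rt; then 1 M HCl to pH 3
Reagents that add atoms: lithium hydroxide, SMILES [Li+].[OH-]
Why: Ester saponification; neither peroxide-bearing carbon carries hydrogen, so Kornblum–DeLaMare cleavage is excluded, the low temperature disfavours E1cB ring opening, and no stereocentre is affected.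

**Compound list**

1 | (R)-citronellal | C[C@H](CCC=C(C)C)CC=O | starting material
2 | 6-phenylhex-1-ene | C=CCCCCc1ccccc1 | starting material
3 | (3R)-3-methyl-11-phenylundec-6-enal (E/Z mixture) | C[C@H](CCC=CCCCCc1ccccc1)CC=O | intermediate
4 | (3R)-3-methyl-11-phenylundecanal | C[C@H](CCCCCCCCc1ccccc1)CC=O | intermediate
5 | 1-(triphenylphosphoranylidene)propan-2-one | CC(=O)C=P(c1ccccc1)(c1ccccc1)c1ccccc1 | starting material
6 | (3E,6R)-6-methyl-14-phenyltetradec-3-en-2-one | C[C@H](CCCCCCCCc1ccccc1)C/C=C/C(C)=O | intermediate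
7 | (4S,6R)-4,6-dimethyl-14-phenyltetradecan-2-one | C[C@H](CCCCCCCCc1ccccc1)C[C@H](C)CC(C)=O | intermediate
8 | diethyl (4S,6R)-4,6-dimethyl-14-phenyltetradec-1-en-2-yl phosphate (enol phosphate, formed in the flask) | C[C@H](CCCCCCCCc1ccccc1)C[C@H](C)CC(=C)OP(=O)(OCC)OCC | intermediate
9 | (4S,6R)-4,6-dimethyl-14-phenyltetradec-1-yne | C[C@H](CCCCCCCCc1ccccc1)C[C@H](C)CC#C | intermediate
10 | [(1E,4S,6R)-2,4,6-trimethyl-14-phenyltetradec-1-en-1-yl]dimethylaluminium (alkenylalane, formed in the flask) | C[C@H](CCCCCCCCc1ccccc1)C[C@H](C)C/C(C)=C/[Al](C)C | intermediate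
11 | (1E,4S,6R)-1-iodo-2,4,6-trimethyl-14-phenyltetradec-1-ene | C[C@H](CCCCCCCCc1ccccc1)C[C@H](C)C/C(C)=C/I | intermediate
12 | [(1E,4S,6R)-2,4,6-trimethyl-14-phenyltetradec-1-en-1-yl]lithium (alkenyllithium, formed in the flask) | C[C@H](CCCCCCCCc1ccccc1)C[C@H](C)C/C(C)=C/[Li] | intermediate
13 | (3E,6S,8R)-4,6,8-trimethyl-16-phenylhexadec-3-en-2-one | C[C@H](CCCCCCCCc1ccccc1)C[C@H](C)C/C(C)=C/C(C)=O | intermediate
14 | hydrogen peroxide | OO | starting material
15 | (4S,6S,8R)-4-hydroperoxy-4,6,8-trimethyl-16-phenylhexadecan-2-one (hydroperoxy ketone, formed in the flask) | C[C@H](CCCCCCCCc1ccccc1)C[C@H](C)C[C@@](C)(CC(C)=O)OO | intermediate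
16 | (5S)-5-[(2S,4R)-2,4-dimethyl-12-phenyldodecyl]-3,5-dimethyl-1,2-dioxolan-3-ol (both C3 epimers) | C[C@H](CCCCCCCCc1ccccc1)C[C@H](C)C[C@@]1(C)CC(C)(O)OO1 | intermediate
17 | (5S)-5-[(2S,4R)-2,4-dimethyl-12-phenyldodecyl]-3-methoxy-3,5-dimethyl-1,2-dioxolane (both C3 epimers) | C[C@H](CCCCCCCCc1ccccc1)C[C@H](C)C[C@@]1(C)CC(C)(OC)OO1 | intermediate
18 | (5S)-5-[(2S,4R)-2,4-dimethyl-12-phenyldodecyl]-3,5-dimethyl-1,2-dioxolan-3-ylium (peroxycarbenium ion, formed in the flask) | C[C@H](CCCCCCCCc1ccccc1)C[C@H](C)C[C@@]1(C)CC(C)=[O+]O1 | intermediate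
19 | methyl 2-[(3R,5S)-5-[(2S,4R)-2,4-dimethyl-12-phenyldodecyl]-3,5-dimethyl-1,2-dioxolan-3-yl]acetate | C[C@H](CCCCCCCCc1ccccc1)C[C@H](C)C[C@@]1(C)C[C@](C)(CC(=O)OC)OO1 | intermediate
20 | 2-[(3R,5S)-5-[(2S,4R)-2,4-dimethyl-12-phenyldodecyl]-3,5-dimethyl-1,2-dioxolan-3-yl]acetic acid | C[C@H](CCCCCCCCc1ccccc1)C[C@H](C)C[C@@]1(C)C[C@](C)(CC(=O)O)OO1 | target

**Totals**

Total step count: 11. Longest linear sequence: 11 steps, from 1 to 20.

**Steps most likely to fail**

1. Step 8 (the step that goes beyond known chemistry). Conjugate addition at the doubly substituted β-carbon may be slow or reversible, the catalyst may discriminate weakly between the methyl and CH2R faces, and 13 may scramble E/Z through the dienamine; each lowers selectivity at ring C5.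
 Fallback with known chemistry, setting out from 13 and returning at 17. Corey–Bakshi–Shibata reduction of 13 ((R)-2-methyl-CBS-oxazaborolidine, BH3·SMe2) should give (2S,3E,6S,8R)-4,6,8-trimethyl-16-phenylhexadec-3-en-2-ol F1. Hydroxyl-directed mCPBA epoxidation, threo-selective because of allylic 1,3-strain from the C4 methyl, should give (1S)-1-[(2R,3R)-3-[(2S,4R)-2,4-dimethyl-12-phenyldodecyl]-3-methyloxiran-2-yl]ethan-1-ol F2. NaAlH2(OCH2CH2OCH3)2 delivers hydride to the carbon next to the carbinol, giving (2S,4R,6S,8R)-4,6,8-trimethyl-16-phenylhexadecane-2,4-diol F3. Selective mesylation of the secondary hydroxyl (MsCl, Et3N) gives (2S,4R,6S,8R)-4-hydroxy-4,6,8-trimethyl-16-phenylhexadecan-2-yl methanesulfonate F4, and KOt-Bu closes (2R,4R)-2-[(2S,4R)-2,4-dimethyl-12-phenyldodecyl]-2,4-dimethyloxetane F5 with the tertiary C–O bond intact. Ethereal H2O2 with Me3SiOTf opens the oxetane at the tertiary carbon with inversion, giving (2R,4S,6S,8R)-4-hydroperoxy-4,6,8-trimethyl-16-phenylhexadecan-2-ol F6. The hydroperoxide is masked with 2-methoxypropene and PPTS as (2R,4S,6S,8R)-4-[(2-methoxypropan-2-yl)peroxy]-4,6,8-trimethyl-16-phenylhexadecan-2-ol F7, and Dess–Martin oxidation gives (4S,6S,8R)-4-[(2-methoxypropan-2-yl)peroxy]-4,6,8-trimethyl-16-phenylhexadecan-2-one F8. p-TsOH in MeOH then unmasks the hydroperoxide, which closes onto the ketone and is ketalised to 17.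

2. Step 10. Capture of the planar peroxycarbenium ion may show poor facial selectivity, since methyl and CH2R at C5 differ little, and TiCl4 may trigger heterolysis of the O–O bond.
 Fallback setting out from 17 and returning at 20, bypassing steps 10 and 11. Hosomi–Sakurai allylation (allyltrimethylsilane, SnCl4, CH2Cl2, −78 °C), a documented trans-selective capture of dioxolan-3-ylium ions, should give (3S,5S)-5-[(2S,4R)-2,4-dimethyl-12-phenyldodecyl]-3,5-dimethyl-3-(prop-2-en-1-yl)-1,2-dioxolane F9. Ozonolysis (O3, CH2Cl2/MeOH, −78 °C; Me2S) gives 2-[(3R,5S)-5-[(2S,4R)-2,4-dimethyl-12-phenyldodecyl]-3,5-dimethyl-1,2-dioxolan-3-yl]acetaldehyde F10. Pinnick oxidation (NaClO2, NaH2PO4, 2-methylbut-2-ene, t-BuOH/H2O) gives 20 without any basic step.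

3. Step 4. The Grignard reagent may add 1,2 to the methyl ketone in competition with conjugate addition, and catalyst control over the new methyl centre may be incomplete.
 Fallback setting out from 4 and returning at 9, which also bypasses step 5. Wittig olefination of 4 with methyl (triphenylphosphoranylidene)acetate gives methyl (2E,5R)-5-methyl-13-phenyltridec-2-enoate F11. Conjugate addition of MeMgBr under CuI and the Tol-BINAP enantiomer matched to the 3S centre gives methyl (3S,5R)-3,5-dimethyl-13-phenyltridecanoate F12; an ester cannot undergo the competing ketone 1,2-addition. i-Bu2AlH at −78 °C gives (3S,5R)-3,5-dimethyl-13-phenyltridecanal F13, and Ohira–Bestmann homologation (dimethyl (1-diazo-2-oxopropyl)phosphonate, K2CO3, MeOH) gives 9.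

**Further compounds**

F1 | step 8 | (2S,3E,6S,8R)-4,6,8-trimethyl-16-phenylhexadec-3-en-2-ol | C[C@H](CCCCCCCCc1ccccc1)C[C@H](C)C/C(C)=C/[C@H](C)O
F2 | step 8 | (1S)-1-[(2R,3R)-3-[(2S,4R)-2,4-dimethyl-12-phenyldodecyl]-3-methyloxiran-2-yl]ethan-1-ol | C[C@H](CCCCCCCCc1ccccc1)C[C@H](C)C[C@@]1(C)O[C@@H]1[C@H](C)O
F3 | step 8 | (2S,4R,6S,8R)-4,6,8-trimethyl-16-phenylhexadecane-2,4-diol | C[C@H](CCCCCCCCc1ccccc1)C[C@H](C)C[C@@](C)(O)C[C@H](C)O
F4 | step 8 | (2S,4R,6S,8R)-4-hydroxy-4,6,8-trimethyl-16-phenylhexadecan-2-yl methanesulfonate | C[C@H](CCCCCCCCc1ccccc1)C[C@H](C)C[C@@](C)(O)C[C@H](C)OS(C)(=O)=O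
F5 | step 8 | (2R,4R)-2-[(2S,4R)-2,4-dimethyl-12-phenyldodecyl]-2,4-dimethyloxetane | C[C@H](CCCCCCCCc1ccccc1)C[C@H](C)C[C@]1(C)C[C@@H](C)O1
F6 | step 8 | (2R,4S,6S,8R)-4-hydroperoxy-4,6,8-trimethyl-16-phenylhexadecan-2-ol | C[C@H](CCCCCCCCc1ccccc1)C[C@H](C)C[C@](C)(OO)C[C@@H](C)O
F7 | step 8 | (2R,4S,6S,8R)-4-[(2-methoxypropan-2-yl)peroxy]-4,6,8-trimethyl-16-phenylhexadecan-2-ol | C[C@H](CCCCCCCCc1ccccc1)C[C@H](C)C[C@](C)(OOC(C)(C)OC)C[C@@H](C)O
F8 | step 8 | (4S,6S,8R)-4-[(2-methoxypropan-2-yl)peroxy]-4,6,8-trimethyl-16-phenylhexadecan-2-one | C[C@H](CCCCCCCCc1ccccc1)C[C@H](C)C[C@](C)(OOC(C)(C)OC)CC(C)=O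
F9 | step 10 | (3S,5S)-5-[(2S,4R)-2,4-dimethyl-12-phenyldodecyl]-3,5-dimethyl-3-(prop-2-en-1-yl)-1,2-dioxolane | C[C@H](CCCCCCCCc1ccccc1)C[C@H](C)C[C@@]1(C)C[C@](C)(CC=C)OO1
F10 | step 10 | 2-[(3R,5S)-5-[(2S,4R)-2,4-dimethyl-12-phenyldodecyl]-3,5-dimethyl-1,2-dioxolan-3-yl]acetaldehyde | C[C@H](CCCCCCCCc1ccccc1)C[C@H](C)C[C@@]1(C)C[C@](C)(CC=O)OO1
F11 | step 4 | methyl (2E,5R)-5-methyl-13-phenyltridec-2-enoate | C[C@H](CCCCCCCCc1ccccc1)C/C=C/C(=O)OC
F12 | step 4 | methyl (3S,5R)-3,5-dimethyl-13-phenyltridecanoate | C[C@H](CCCCCCCCc1ccccc1)C[C@H](C)CC(=O)OC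
F13 | step 4 | (3S,5R)-3,5-dimethyl-13-phenyltridecanal | C[C@H](CCCCCCCCc1ccccc1)C[C@H](C)CC=O
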